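**Plan**

- Labels: ring A is C1 (quaternary), C2 (ketone), C3 (acyl-bearing), C4 (enol), C5 (on the pyran oxygen), C6; ring B is O, C2' (gem-dimethyl), C3', C4' (on C6). The rings share C5–C6, so ring B is the formal [4+2] adduct of a C5 aldehyde and the dienyl chain C6=C4'–C3'=C2'Me2 carried by C1.
- Retrosynthesis, in order: the C3-acyl/C4-enol pair is folded into an isoxazole (N–O bond); C5=C6 is saturated; C5–C6 and O–C2' are cut together; C2–C3 is cut to a 4-lithioisoxazole and an aldehyde; C6=C4' is cut by olefination; C1–CH3 and C1–prenyl are cut to enolate alkylations of malate.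
- Forward: the C1 chain comes from diethyl (S)-malate (steps 1–7) and the isoxazole from 3-phenylpropanal (steps 8–10). They are joined at C2–C3 (step 11), rings A and B close together in step 14, then C5=C6 is introduced and the isoxazole is opened to the triketone.
- Stereochemistry: C1 is the only stereocentre of the target. It is set in step 2 by a second Fráter–Seebach alkylation under control of the malate carbinol, which is then excised. C5 and C6 of the cycloadduct are transient.

Key step: step 14

Assumption: 28 is a β-triketone whose enol tautomers equilibrate, so the tautomer drawn is taken as the target; 3 (C3 epimers) and 23 (C5/C6 diastereomers) are carried on as mixtures because these centres are planarised in the following step.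

**Route**

Step 1
Reactants: 1 diethyl (2S)-2-hydroxybutanedioate; 2 1-bromo-3-methylbut-2-ene
Product: 3 diethyl (2S,3R)-2-hydroxy-3-(3-methylbut-2-en-1-yl)butanedioate
Conditions: LiN(iPr)2 (2.1 equiv), THF, −78 → −20 °C; 2, −78 → −5 °C; H2O
Reagents that add atoms: none
Why: Fráter–Seebach alkylation, in which the chelated dilithium alkoxide–enolate of the β-hydroxy ester is alkylated at malate C3 anti to the C2 ester group, so the (2S,3R) epimer should predominate.

Step 2
Reactants: 3 diethyl (2S,3R)-2-hydroxy-3-(3-methylbut-2-en-1-yl)butanedioate; 4 iodomethane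
Product: 5 diethyl (2S,3S)-2-hydroxy-3-methyl-3-(3-methylbut-2-en-1-yl)butanedioate
Conditions: LiN(iPr)2 (2.2 equiv), THF/DMPU, −78 → −20 °C; 4, −78 → −10 °C; H2O; chromatography
Reagents that add atoms: none
Why: second Fráter–Seebach alkylation, in which the chelated tetrasubstituted enolate has a fixed geometry and should take up iodomethane on the face used by prenyl bromide in step 1, so that the malate C2 carbinol sets the quaternary carbon as (3S), the later C1 of the target, the minor diastereomer being removed by chromatography.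

Step 3
Reactants: 5 diethyl (2S,3S)-2-hydroxy-3-methyl-3-(3-methylbut-2-en-1-yl)butanedioate
Product: 6 (2S,3S)-3-(ethoxycarbonyl)-2-hydroxy-3,6-dimethylhept-5-enoic acid
Conditions: LiOH·H2O (1.1 equiv), THF/H2O, 0 °C; then 1 M HCl
Reagents that add atoms: lithium hydroxide, [Li+].[OH-]
Why: chemoselective saponification, since the α-hydroxy ester is far more accessible and more electrophilic than the ester on the quaternary carbon.

Step 4
Reactants: 6 (2S,3S)-3-(ethoxycarbonyl)-2-hydroxy-3,6-dimethylhept-5-enoic acid
Product: 7 ethyl (2S)-2-formyl-2,5-dimethylhex-4-enoate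
Conditions: Pb(OAc)4 (1.1 equiv), CH2Cl2, 0 °C → rt
Reagents that add atoms: none
Why: oxidative decarboxylation of an α-hydroxy acid by Pb(OAc)4 turns the controlling carbinol carbon into the formyl group and leaves the quaternary centre, which has no α-hydrogen and cannot epimerise.

Step 5
Reactants: 2 1-bromo-3-methylbut-2-ene; 8 triethyl phosphite
Product: 9 diethyl (3-methylbut-2-en-1-yl)phosphonate
Conditions: neat, 120 °C, EtBr distilled off
Reagents that add atoms: none
Why: Michaelis–Arbuzov reaction of a primary allylic bromide at its unhindered CH2 terminus.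

Step 6
Reactants: 7 ethyl (2S)-2-formyl-2,5-dimethylhex-4-enoate; 9 diethyl (3-methylbut-2-en-1-yl)phosphonate
Product: 10 ethyl (2S,3E)-2,6-dimethyl-2-(3-methylbut-2-en-1-yl)hepta-3,5-dienoate
Conditions: 9, n-BuLi, THF, −78 °C; then 7, −78 → 40 °C
Reagents that add atoms: none
Why: Horner–Wadsworth–Emmons olefination with an allylic phosphonate anion, which reacts through its α-carbon with the aldehyde (not the hindered ester) and should give the (E)-disubstituted alkene of the diene.

Step 7
Reactants: 10 ethyl (2S,3E)-2,6-dimethyl-2-(3-methylbut-2-en-1-yl)hepta-3,5-dienoate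
Product: 11 (2S,3E)-2,6-dimethyl-2-(3-methylbut-2-en-1-yl)hepta-3,5-dienal
Conditions: iBu2AlH (1.1 equiv), CH2Cl2, −78 °C; MeOH, then aq. KNaC4H4O6 (potassium sodium tartrate)
Reagents that add atoms: none
Why: partial ester reduction, in which the tetrahedral aluminium hemiacetal of the α-quaternary ester should persist at −78 °C and release the aldehyde only on work-up.

Step 8
Reactants: 12 3-phenylpropanal
Product: 13 3-phenylpropanal oxime
Conditions: NH2OH (50% aq.), EtOH, rt
Reagents that add atoms: hydroxylamine, NO
Why: oxime formation by condensation of the aldehyde with hydroxylamine.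

Step 9
Reactants: 13 3-phenylpropanal oxime; 14 3,3-diethoxyprop-1-yne
Product: 17 5-(diethoxymethyl)-3-(2-phenylethyl)-1,2-oxazole, via N-hydroxy-3-phenylpropanimidoyl chloride 15 (not isolated), via 3-phenylpropanenitrile oxide 16 (not isolated)
Conditions: N-chlorosuccinimide, DMF, rt; then 14 (2 equiv), Et3N (slow addition), 0 °C → rt
Reagents that add atoms: none
Why: chlorination of the aldoxime and dehydrochlorination give the nitrile oxide, whose Huisgen 1,3-dipolar cycloaddition to a terminal alkyne places the alkyne substituent at isoxazole C5.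

Step 10
Reactants: 17 5-(diethoxymethyl)-3-(2-phenylethyl)-1,2-oxazole
Product: 18 4-bromo-5-(diethoxymethyl)-3-(2-phenylethyl)-1,2-oxazole
Conditions: N-bromosuccinimide (1.1 equiv), DMF, 50 °C, dark
Reagents that add atoms: N-bromosuccinimide, O=C1CCC(=O)N1Br
Why: electrophilic aromatic bromination at C4, the only free and the most electron-rich position of a 3,5-disubstituted isoxazole, under non-acidic conditions that spare the acetal.

Step 11
Reactants: 18 4-bromo-5-(diethoxymethyl)-3-(2-phenylethyl)-1,2-oxazole; 11 (2S,3E)-2,6-dimethyl-2-(3-methylbut-2-en-1-yl)hepta-3,5-dienal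
Product: 20 (2S,3E)-1-[5-(diethoxymethyl)-3-(2-phenylethyl)-1,2-oxazol-4-yl]-2,6-dimethyl-2-(3-methylbut-2-en-1-yl)hepta-3,5-dien-1-ol, via 4-lithioisoxazole acetal 19 (not isolated)
Conditions: 18, n-BuLi (1.05 equiv), THF, −78 °C; then 11, −78 → −40 °C; H2O
Reagents that add atoms: none
Why: bromine–lithium exchange at −78 °C should outrun lateral deprotonation, and the 4-lithioisoxazole then undergoes 1,2-addition to the non-enolisable aldehyde, the carbinol configuration being irrelevant because it is oxidised next.

Step 12
Reactants: 20 (2S,3E)-1-[5-(diethoxymethyl)-3-(2-phenylethyl)-1,2-oxazol-4-yl]-2,6-dimethyl-2-(3-methylbut-2-en-1-yl)hepta-3,5-dien-1-ol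
Product: 21 (2S,3E)-1-[5-(diethoxymethyl)-3-(2-phenylethyl)-1,2-oxazol-4-yl]-2,6-dimethyl-2-(3-methylbut-2-en-1-yl)hepta-3,5-dien-1-one
Conditions: Dess–Martin periodinane, NaHCO3, CH2Cl2, rt
Reagents that add atoms: none
Why: Dess–Martin oxidation copes with the hindered secondary alcohol, and the buffer keeps the acetal and the diene intact.

Step 13
Reactants: 21 (2S,3E)-1-[5-(diethoxymethyl)-3-(2-phenylethyl)-1,2-oxazol-4-yl]-2,6-dimethyl-2-(3-methylbut-2-en-1-yl)hepta-3,5-dien-1-one
Product: 22 4-[(2S,3E)-2,6-dimethyl-2-(3-methylbut-2-en-1-yl)hepta-3,5-dienoyl]-3-(2-phenylethyl)-1,2-oxazole-5-carbaldehyde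
Conditions: 2 M aq. HCl/THF (1:4), rt; used at once
Reagents that add atoms: water, O
Why: acid-catalysed acetal hydrolysis, for which dilute acid at room temperature should suffice without protonating the diene or the prenyl alkene.

Step 14
Reactants: 22 4-[(2S,3E)-2,6-dimethyl-2-(3-methylbut-2-en-1-yl)hepta-3,5-dienoyl]-3-(2-phenylethyl)-1,2-oxazole-5-carbaldehyde
Product: 23 isoxazole-fused cycloadduct in which ring A (C1 S-configured; C2 ketone; C3/C4 = isoxazole C4/C5; C5–H; C6–H) is fused through C5–C6 to a 2,2-dimethyl-3,6-dihydro-2H-pyran (C5/C6 diastereomers)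
Conditions: BF3·OEt2 (1.2 equiv), CH2Cl2, −78 → −20 °C; aq. NaHCO3
Reagents that add atoms: none
Why: BF3 binds the aldehyde oxygen of 22, the diene terminus C6 attacks the activated carbonyl carbon C5 and the oxygen closes on the dimethyl-substituted terminus C2' in a concerted but asynchronous [4+2] with allyl-cation character that is best carried by C2'. The closest known reaction type is the Lewis-acid-promoted carbonyl hetero-Diels–Alder (Prins-type) addition of aldehydes to 4-methylpenta-1,3-dienes giving 2,2-dimethyl-3,6-dihydro-2H-pyrans, run here in its intramolecular type 1 form. Ring A closes by 6-exo-trig attack of C6 on the aldehyde carbon along the four-atom tether C1–C2–C3–C4 (fused mode), and ring B is the six-membered cycloadduct ring itself, closed by the C5–C6 and O–C2' bonds. C5 and C6 arise together: their relative configuration follows from suprafacial addition across the (E)-C6=C4' bond in the tether-constrained transition state (cis fusion expected) and the diene face is chosen by the C1 stereocentre, but both carbons become sp2 in step 15, so every diastereomer is carried on. The step needs the diene and not the prenyl alkene to act as nucleophile, and oxygen rather than proton loss to quench the allyl cation: the diene closes a six-membered ring where the prenyl group would need a seven-membered one, the gem-dimethyl terminus localises the charge at C2' within reach of oxygen, and the isoxazole holds the aldehyde cis to the acyl tether and keeps it non-enolisable.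

Step 15
Reactants: 23 isoxazole-fused cycloadduct (C5/C6 diastereomers)
Product: 26 isoxazole-fused 2,2-dimethyl-2H-pyran tricycle (as 23 but with a C5=C6 double bond), via C5 phenylselenide 24 (not isolated), via C5 selenoxide 25 (not isolated)
Conditions: LiN(SiMe3)2 (1.1 equiv), THF, −78 °C; PhSeCl (1.0 equiv), −78 °C; then pyridine, 30% aq. H2O2, 0 °C → rt
Reagents that add atoms: none
Why: C5–H is a lateral proton of a 5-alkylisoxazole and vinylogously α to the C2 ketone, so the amide base should give the extended enolate, which is selenenylated at C5 with rearomatisation of the isoxazole, and selenoxide syn-elimination with C6–H then gives the C5=C6 enol ether (lateral metalation followed by selenoxide elimination).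

Step 16
Reactants: 26 isoxazole-fused 2,2-dimethyl-2H-pyran tricycle
Product: 27 (5S)-7-(1-amino-3-phenylpropylidene)-2,2,5-trimethyl-5-(3-methylbut-2-en-1-yl)-2H-chromene-6,8(5H,7H)-dione
Conditions: Mo(CO)6 (1.0 equiv), MeCN/H2O (15:1), 80 °C
Reagents that add atoms: none
Why: reductive N–O cleavage of the isoxazole by Mo(CO)6 in wet acetonitrile gives the vinylogous amide and leaves the alkenes and the 2H-pyran untouched.

Step 17
Reactants: 27 (5S)-7-(1-amino-3-phenylpropylidene)-2,2,5-trimethyl-5-(3-methylbut-2-en-1-yl)-2H-chromene-6,8(5H,7H)-dione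
Product: 28 (5S)-8-hydroxy-2,2,5-trimethyl-5-(3-methylbut-2-en-1-yl)-7-(3-phenylpropanoyl)-2H-chromen-6(5H)-one
Conditions: 1 M aq. NaOH, EtOH, 50 °C; then 1 M HCl to pH 3, 0 °C
Reagents that add atoms: water, O
Why: hydrolysis of the primary enaminone by addition–elimination of hydroxide at the amino-bearing carbon, with loss of ammonia, frees the enolised β-triketone as in the isoxazole route to 2-acylcyclohexane-1,3-diones, while the quaternary C1 cannot epimerise.

**Compound list**

1 | diethyl (2S)-2-hydroxybutanedioate (diethyl L-malate) | CCOC(=O)C[C@H](O)C(=O)OCC | starting material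
2 | 1-bromo-3-methylbut-2-ene (prenyl bromide) | CC(C)=CCBr | starting material
3 | diethyl (2S,3R)-2-hydroxy-3-(3-methylbut-2-en-1-yl)butanedioate (major C3 epimer) | CCOC(=O)[C@H](CC=C(C)C)[C@H](O)C(=O)OCC | intermediate
4 | iodomethane | CI | starting material
5 | diethyl (2S,3S)-2-hydroxy-3-methyl-3-(3-methylbut-2-en-1-yl)butanedioate | CCOC(=O)[C@](CC=C(C)C)(C)[C@H](O)C(=O)OCC | intermediate
6 | (2S,3S)-3-(ethoxycarbonyl)-2-hydroxy-3,6-dimethylhept-5-enoic acid | CCOC(=O)[C@](CC=C(C)C)(C)[C@H](O)C(=O)O | intermediate
7 | ethyl (2S)-2-formyl-2,5-dimethylhex-4-enoate | CCOC(=O)[C@](CC=C(C)C)(C)C=O | intermediate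
8 | triethyl phosphite | CCOP(OCC)OCC | starting material
9 | diethyl (3-methylbut-2-en-1-yl)phosphonate | CCOP(=O)(CC=C(C)C)OCC | intermediate
10 | ethyl (2S,3E)-2,6-dimethyl-2-(3-methylbut-2-en-1-yl)hepta-3,5-dienoate | CCOC(=O)[C@](CC=C(C)C)(C)/C=C/C=C(C)C | intermediate
11 | (2S,3E)-2,6-dimethyl-2-(3-methylbut-2-en-1-yl)hepta-3,5-dienal | O=C[C@](CC=C(C)C)(C)/C=C/C=C(C)C | intermediate
12 | 3-phenylpropanal | O=CCCc1ccccc1 | starting material
13 | 3-phenylpropanal oxime (E/Z mixture) | ON=CCCc1ccccc1 | intermediate
14 | 3,3-diethoxyprop-1-yne | C#CC(OCC)OCC | starting material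
15 | N-hydroxy-3-phenylpropanimidoyl chloride | ON=C(Cl)CCc1ccccc1 | intermediate (not isolated)
16 | 3-phenylpropanenitrile oxide | [O-][N+]#CCCc1ccccc1 | intermediate (not isolated)
17 | 5-(diethoxymethyl)-3-(2-phenylethyl)-1,2-oxazole | CCOC(OCC)c1cc(CCc2ccccc2)no1 | intermediate
18 | 4-bromo-5-(diethoxymethyl)-3-(2-phenylethyl)-1,2-oxazole | CCOC(OCC)c1onc(CCc2ccccc2)c1Br | intermediate
19 | [5-(diethoxymethyl)-3-(2-phenylethyl)-1,2-oxazol-4-yl]lithium | CCOC(OCC)c1onc(CCc2ccccc2)c1[Li] | intermediate (not isolated)
20 | (2S,3E)-1-[5-(diethoxymethyl)-3-(2-phenylethyl)-1,2-oxazol-4-yl]-2,6-dimethyl-2-(3-methylbut-2-en-1-yl)hepta-3,5-dien-1-ol (carbinol epimers) | CCOC(OCC)c1onc(CCc2ccccc2)c1C(O)[C@](CC=C(C)C)(C)/C=C/C=C(C)C | intermediate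
21 | (2S,3E)-1-[5-(diethoxymethyl)-3-(2-phenylethyl)-1,2-oxazol-4-yl]-2,6-dimethyl-2-(3-methylbut-2-en-1-yl)hepta-3,5-dien-1-one | CCOC(OCC)c1onc(CCc2ccccc2)c1C(=O)[C@](CC=C(C)C)(C)/C=C/C=C(C)C | intermediate
22 | 4-[(2S,3E)-2,6-dimethyl-2-(3-methylbut-2-en-1-yl)hepta-3,5-dienoyl]-3-(2-phenylethyl)-1,2-oxazole-5-carbaldehyde | O=Cc1onc(CCc2ccccc2)c1C(=O)[C@](CC=C(C)C)(C)/C=C/C=C(C)C | intermediate
23 | isoxazole-fused cycloadduct: ring A (C1 S with methyl and prenyl; C2 ketone; C3/C4 = isoxazole C4/C5, isoxazole C3 bearing 2-phenylethyl; C5–H on the pyran oxygen; C6–H) fused through C5–C6 to a 2,2-dimethyl-3,6-dihydro-2H-pyran with a C3'=C4' double bond; C5/C6 diastereomers, cis fusion expected | CC(C)=CC[C@]1(C)C(=O)c2c(CCc3ccccc3)noc2C2OC(C)(C)C=CC12 | intermediate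
24 | C5 phenylselenide of 23 (C5/C6 diastereomers) | CC(C)=CC[C@]1(C)C(=O)c2c(CCc3ccccc3)noc2C2([Se]c3ccccc3)OC(C)(C)C=CC12 | intermediate (not isolated)
25 | C5 selenoxide of 23 (diastereomers) | CC(C)=CC[C@]1(C)C(=O)c2c(CCc3ccccc3)noc2C2([Se](=O)c3ccccc3)OC(C)(C)C=CC12 | intermediate (not isolated)
26 | isoxazole-fused 2,2-dimethyl-2H-pyran tricycle: as 23 with a C5=C6 double bond; the 7-acyl/8-hydroxy pair of 28 tied up as a 3-(2-phenylethyl)isoxazole | CC(C)=CC[C@]1(C)C(=O)c2c(CCc3ccccc3)noc2C2=C1C=CC(C)(C)O2 | intermediate
27 | (5S)-7-(1-amino-3-phenylpropylidene)-2,2,5-trimethyl-5-(3-methylbut-2-en-1-yl)-2H-chromene-6,8(5H,7H)-dione (push–pull alkene, geometry not fixed) | CC(C)=CC[C@]1(C)C(=O)C(=C(N)CCc2ccccc2)C(=O)C2=C1C=CC(C)(C)O2 | intermediate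
28 | (5S)-8-hydroxy-2,2,5-trimethyl-5-(3-methylbut-2-en-1-yl)-7-(3-phenylpropanoyl)-2H-chromen-6(5H)-one (CNP0120278.1) | CC(C)=CC[C@]1(C)C(=O)C(C(=O)CCc2ccccc2)=C(O)C2=C1C=CC(C)(C)O2 | target

**Count and risks**

Total step count: 17. Longest linear sequence: 13 steps (1–4, 6, 7, 11–17).

Steps most likely to fail:

Step 14. The flat, sp2-rich tether may keep the diene from reaching the s-cis geometry over the complexed carbonyl, so that the allyl cation formed after C5–C6 bonding collapses by proton loss or fluoride capture, or the prenyl alkene reacts instead. The fallback builds ring B first without a tether and closes ring A afterwards by anionic cycloacylation. It sets out from 18 and 10: acetal 18 is hydrolysed (2 M HCl, THF) to 4-bromo-3-(2-phenylethyl)-1,2-oxazole-5-carbaldehyde F1, which is combined with diene ester 10 under BF3·OEt2 in an intermolecular carbonyl hetero-Diels–Alder reaction to give the dihydropyran bromo ester F2. Bromine–lithium exchange on F2 (n-BuLi, THF, −100 °C) and attack of the resulting 4-lithioisoxazole on the neighbouring ethyl ester (Parham cyclisation) close ring A, and the route is rejoined at 23.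

Step 15. Selenenylation may occur on the face that leaves the selenoxide without a syn hydrogen at C6, and the selenium electrophile or the peroxide may attack the prenyl double bond. The fallback replaces the syn-elimination by an ionic one and sets out from 23: the same extended enolate (LiN(SiMe3)2, THF, −78 °C) is quenched with hexachloroethane to give the C5 chloro ether F3, and DBU (toluene, 60 °C) removes hydrogen chloride by an anti or ionisation pathway that needs no syn hydrogen. The route is rejoined at 26.

Step 11. Addition of the doubly ortho-substituted aryllithium to the neopentyl-type aldehyde may be slow, and proton transfer from the acetal C–H may quench 19 first. The fallback builds the isoxazole on the chain instead and sets out from 11: lithiated 14 (n-BuLi, THF, −78 °C) adds to 11 to give the propargylic alcohol F4, and Dess–Martin oxidation gives the ynone F5. Cycloaddition of nitrile oxide 16 (generated from 13 through 15 as in step 9) to this internal ynone should place the acyl group at isoxazole C4, the electron-poor alkyne outcompeting the hindered alkenes. The route is rejoined at 21.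

Further compounds
F1 | step 14 | 4-bromo-3-(2-phenylethyl)-1,2-oxazole-5-carbaldehyde | O=Cc1onc(CCc2ccccc2)c1Br
F2 | step 14 | ethyl (2S)-2-{2-[4-bromo-3-(2-phenylethyl)-1,2-oxazol-5-yl]-6,6-dimethyl-3,6-dihydro-2H-pyran-3-yl}-2,5-dimethylhex-4-enoate (ring diastereomers) | CCOC(=O)[C@](CC=C(C)C)(C)C1C=CC(C)(C)OC1c1onc(CCc2ccccc2)c1Br
F3 | step 15 | C5 chloro ether of 23 (diastereomers) | CC(C)=CC[C@]1(C)C(=O)c2c(CCc3ccccc3)noc2C2(Cl)OC(C)(C)C=CC12
F4 | step 11 | (5S,6E)-1,1-diethoxy-5,9-dimethyl-5-(3-methylbut-2-en-1-yl)deca-6,8-dien-2-yn-4-ol (carbinol epimers) | CCOC(OCC)C#CC(O)[C@](CC=C(C)C)(C)/C=C/C=C(C)C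
F5 | step 11 | (5S,6E)-1,1-diethoxy-5,9-dimethyl-5-(3-methylbut-2-en-1-yl)deca-6,8-dien-2-yn-4-one | CCOC(OCC)C#CC(=O)[C@](CC=C(C)C)(C)/C=C/C=C(C)C
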